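**Retrosynthetic overview**

1. Target 26 ⇒ desilylation and C‑acylation at the methyl group of ring methyl ketone 20 with the silyl‑protected feruloyl chloride 24.
2. 20 ⇒ gem‑diester 15 by Krapcho loss of one ester, equilibration of C1 to the all‑equatorial (all‑trans) epimer and ester → N‑methoxy‑N‑methylamide → methyl ketone.
3. 15 ⇒ acyclic benzylic methyl ether/(Z)‑vinylsilane 12 by disconnection of C5–C6. The strategy rests on C6 of the cyclohexene ring, which is both benzylic to the 3,4‑dimethoxyphenyl ring and allylic to C4=C5: a cation at C6 can be captured by the silicon‑bearing C5 of a vinylsilane, and loss of silicon leaves the alkene at C4=C5.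
4. 12 ⇒ alkyne 5 by C1–C6 alkylation with the α‑chloro ether of veratraldehyde, alkyne C‑silylation and cis reduction; 5 ⇒ tosylated coniferaldehyde 2 + dimethyl malonate by Ohira–Bestmann homologation and an amine‑catalysed Michael addition that sets C2.
5. Ring order: the three arene rings are bought; the cyclohexene is the only ring made (step 8).

Key step: step 8

**Remarks**

- Ring locants follow the target as drawn: C1 bears the acyl group, C2 the 4‑hydroxy‑3‑methoxyphenyl group, C3 is CH2, C4=C5 is the ring alkene, C6 bears the 3,4‑dimethoxyphenyl group. Names of ring compounds keep these locants (hence "cyclohex‑4‑ene"). Ts = 4‑methylbenzenesulfonyl, TBS = tert‑butyldimethylsilyl.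
- The phenol of the C2 aryl ring is carried as its tosylate up to and through the cyclisation. A donor ether there would make that ring a competing nucleophile for the C6 cation (indane closure) and would allow C1–C2 fragmentation to a second benzylic cation. The tosylate is exchanged for a TBS ether afterwards.
- The descriptor of the benzylic carbon changes from S (4, 5) to R (9–15) and back to S (16–26) only through CIP priorities; no bond at that carbon is touched after step 2.

**Step 1**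
Reactants: 1 coniferaldehyde
Product: 2 (E)-3-[3-methoxy-4-(tosyloxy)phenyl]prop-2-enal
Conditions: TsCl, Et3N, DMAP (cat.), CH2Cl2, 0 °C → rt
Reagents that add atoms: 4-methylbenzenesulfonyl chloride, Cc1ccc(cc1)S(Cl)(=O)=O
Why: O‑sulfonylation of the phenol gives an aryl sulfonate that should survive the bases, the borane and the Lewis acid ahead and keeps this ring electron‑poor for the key step.

**Step 2**
Reactants: 2 (E)-3-[3-methoxy-4-(tosyloxy)phenyl]prop-2-enal; 3 dimethyl malonate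
Product: 4 dimethyl 2-[(1S)-1-[3-methoxy-4-(tosyloxy)phenyl]-3-oxopropyl]malonate
Conditions: (R)-2-{bis[3,5-bis(trifluoromethyl)phenyl][(trimethylsilyl)oxy]methyl}pyrrolidine (10 mol%), EtOH, 0 °C
Reagents that add atoms: none
Why: Iminium‑catalysed asymmetric Michael addition in which the silyloxydiarylmethyl group of the (R)‑catalyst shields the Si face of C‑β of the (E)‑s‑trans iminium ion, so malonate adds to the Re face and sets the future C2 as (S).

**Step 3**
Reactants: 4 dimethyl 2-[(1S)-1-[3-methoxy-4-(tosyloxy)phenyl]-3-oxopropyl]malonate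
Product: 5 dimethyl 2-[(1S)-1-[3-methoxy-4-(tosyloxy)phenyl]but-3-yn-1-yl]malonate
Conditions: dimethyl (1-diazo-2-oxopropyl)phosphonate, K2CO3, MeOH, 0 °C → rt
Reagents that add atoms: dimethyl (1-diazo-2-oxopropyl)phosphonate, CC(=O)C(=[N+]=[N-])P(=O)(OC)OC
Why: Ohira–Bestmann (Seyferth–Gilbert) homologation of the aldehyde under carbonate/methanol conditions that should consume the aldehyde faster than it enolises (no retro‑Michael loss of the stereocentre) and in which methanolysis of the methyl esters is degenerate.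

**Step 4**
Reactants: 6 3,4-dimethoxybenzaldehyde
Product: 7 4-(dimethoxymethyl)-1,2-dimethoxybenzene
Conditions: HC(OMe)3, TsOH·H2O (cat.), MeOH, rt
Reagents that add atoms: trimethyl orthoformate, COC(OC)OC; methanol, CO
Why: Acid‑catalysed acetalisation driven by the orthoester as water scavenger.

**Step 5**
Reactants: 5 dimethyl 2-[(1S)-1-[3-methoxy-4-(tosyloxy)phenyl]but-3-yn-1-yl]malonate; 7 4-(dimethoxymethyl)-1,2-dimethoxybenzene
Product: 9 dimethyl 2-[(3,4-dimethoxyphenyl)(methoxy)methyl]-2-[(1R)-1-[3-methoxy-4-(tosyloxy)phenyl]but-3-yn-1-yl]malonate (both epimers at the methoxy-bearing carbon), via α-chloro ether 8 (not isolated)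
Conditions: 7, AcCl, ZnBr2 (0.1 mol%), toluene, rt; solution added to 5, NaH, THF, 0 °C, then −20 °C → rt
Reagents that add atoms: none
Why: Malonate enolate alkylation with an α‑chloro ether, an SN1‑type electrophile (oxocarbenium ion pair) reactive enough to form the quaternary C1 and the C1–C6 bond; the ether carbon needs no control because it is ionised in step 8.

**Step 6**
Reactants: 9 dimethyl 2-[(3,4-dimethoxyphenyl)(methoxy)methyl]-2-[(1R)-1-[3-methoxy-4-(tosyloxy)phenyl]but-3-yn-1-yl]malonate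
Product: 10 dimethyl 2-[(3,4-dimethoxyphenyl)(methoxy)methyl]-2-[(1R)-1-[3-methoxy-4-(tosyloxy)phenyl]-4-(trimethylsilyl)but-3-yn-1-yl]malonate
Conditions: LDA, THF, −78 °C; TMSCl, −78 → 0 °C
Reagents that add atoms: chlorotrimethylsilane, C[Si](C)(C)Cl
Why: Deprotonation of the terminal alkyne and C‑silylation, clean at this stage because the malonate carbon is now quaternary and the hindered amide base does not add to the esters.

**Step 7**
Reactants: 10 dimethyl 2-[(3,4-dimethoxyphenyl)(methoxy)methyl]-2-[(1R)-1-[3-methoxy-4-(tosyloxy)phenyl]-4-(trimethylsilyl)but-3-yn-1-yl]malonate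
Product: 12 dimethyl 2-[(3,4-dimethoxyphenyl)(methoxy)methyl]-2-[(1R,3Z)-1-[3-methoxy-4-(tosyloxy)phenyl]-4-(trimethylsilyl)but-3-en-1-yl]malonate, via alkenylborane 11 (not isolated)
Conditions: (c-C6H11)2BH, THF, 0 °C → rt; then AcOH, 55 °C
Reagents that add atoms: none
Why: Syn hydroboration of the 1‑silylalkyne (boron on the silicon‑bearing carbon) followed by protonolysis of the C–B bond with retention gives the (Z)‑vinylsilane, and the dialkylborane does not reduce esters.

**Step 8**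
Reactants: 12 dimethyl 2-[(3,4-dimethoxyphenyl)(methoxy)methyl]-2-[(1R,3Z)-1-[3-methoxy-4-(tosyloxy)phenyl]-4-(trimethylsilyl)but-3-en-1-yl]malonate
Product: 15 dimethyl (2R,6S)-6-(3,4-dimethoxyphenyl)-2-[3-methoxy-4-(tosyloxy)phenyl]cyclohex-4-ene-1,1-dicarboxylate, via benzylic cation 13 (not isolated), via β-silyl cation 14 (not isolated)
Conditions: BF3·OEt2 (3–4 equiv), 2,6-di-tert-butyl-4-methylpyridine (0.3 equiv), CH2Cl2, −78 → −20 °C
Reagents that add atoms: none
Why: BF3 ionises the benzylic methyl ether to the 3,4‑dimethoxybenzyl cation 13, which cannot lose a proton because C1 is quaternary, and the (Z)‑vinylsilane captures it through its silicon‑bearing carbon C5 to give the β‑silyl cation 14, which loses Me3Si+ to fluoride so that the alkene sits at C4=C5; the closest known reaction type is the vinylsilane‑terminated cation–alkene cyclisation in its endocyclic mode. The one ring closes by 6‑endo attack on the C4=C5 π bond through a chair‑like array C6–C1–C2–C3–C4–C5, forming the C5–C6 bond. The new stereocentre C6 is controlled by the preset C2: with the C2 aryl group equatorial, the cationic carbon should present its aryl group pseudo‑equatorially, which places the two aryl groups cis, (2R,6S). Regioselectivity (bond to C5 and not 5‑exo attack at C4) follows from β‑silicon stabilisation of charge at C4, and the cis ring alkene requires the (Z)‑silane, in which silicon is replaced with retention. Chemoselectivity over Friedel–Crafts capture by the C2 aryl ring (5‑endo, indane) and over C1–C2 fragmentation to a second benzylic cation is secured by the sulfonate on that ring, which lowers its π‑nucleophilicity and withholds para‑oxygen donation. The hindered pyridine removes adventitious protic acid so that protodesilylation does not precede cyclisation.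

**Step 9**
Reactants: 15 dimethyl (2R,6S)-6-(3,4-dimethoxyphenyl)-2-[3-methoxy-4-(tosyloxy)phenyl]cyclohex-4-ene-1,1-dicarboxylate
Product: 16 methyl (2S,6R)-6-(3,4-dimethoxyphenyl)-2-[3-methoxy-4-(tosyloxy)phenyl]cyclohex-4-ene-1-carboxylate (both epimers at C1)
Conditions: LiCl, H2O, DMSO, 150 °C
Reagents that add atoms: none
Why: Krapcho dealkoxycarbonylation, in which chloride attacks the unhindered ester methyl group and the carboxylate decarboxylates; any tosylate lost under these conditions converges in step 10.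

**Step 10**
Reactants: 16 methyl (2S,6R)-6-(3,4-dimethoxyphenyl)-2-[3-methoxy-4-(tosyloxy)phenyl]cyclohex-4-ene-1-carboxylate (both epimers at C1)
Product: 17 methyl (1R,2S,6R)-6-(3,4-dimethoxyphenyl)-2-(4-hydroxy-3-methoxyphenyl)cyclohex-4-ene-1-carboxylate
Conditions: Mg turnings, MeOH, rt, ultrasound; then NaOMe (0.3 equiv), 60 °C; aq. NH4Cl
Reagents that add atoms: none
Why: Reductive S–O cleavage of the aryl sulfonate by Mg/MeOH (no alkylating by‑product, isolated alkene untouched) followed by methoxide equilibration of the ester α‑carbon sets C1 thermodynamically as the all‑equatorial, all‑trans (1R) epimer.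

**Step 11**
Reactants: 17 methyl (1R,2S,6R)-6-(3,4-dimethoxyphenyl)-2-(4-hydroxy-3-methoxyphenyl)cyclohex-4-ene-1-carboxylate
Product: 18 methyl (1R,2S,6R)-2-{4-[(tert-butyldimethylsilyl)oxy]-3-methoxyphenyl}-6-(3,4-dimethoxyphenyl)cyclohex-4-ene-1-carboxylate
Conditions: TBSCl, imidazole, DMF, rt
Reagents that add atoms: tert-butyldimethylsilyl chloride, CC(C)(C)[Si](C)(C)Cl
Why: Silylation of the phenol so that it is not acylated in step 16 and falls off together with the second silyl ether in step 17.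

**Step 12**
Reactants: 18 methyl (1R,2S,6R)-2-{4-[(tert-butyldimethylsilyl)oxy]-3-methoxyphenyl}-6-(3,4-dimethoxyphenyl)cyclohex-4-ene-1-carboxylate
Product: 19 (1R,2S,6R)-2-{4-[(tert-butyldimethylsilyl)oxy]-3-methoxyphenyl}-6-(3,4-dimethoxyphenyl)-N-methoxy-N-methylcyclohex-4-ene-1-carboxamide
Conditions: MeNH(OMe)·HCl, i-PrMgCl, THF, −20 → 0 °C
Reagents that add atoms: N,O-dimethylhydroxylamine hydrochloride, CNOC.Cl
Why: Aminolysis of the ester by the magnesium amide of N,O‑dimethylhydroxylamine; any epimerisation at C1 returns to the all‑equatorial isomer.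

**Step 13**
Reactants: 19 (1R,2S,6R)-2-{4-[(tert-butyldimethylsilyl)oxy]-3-methoxyphenyl}-6-(3,4-dimethoxyphenyl)-N-methoxy-N-methylcyclohex-4-ene-1-carboxamide
Product: 20 1-[(1R,2S,6R)-2-{4-[(tert-butyldimethylsilyl)oxy]-3-methoxyphenyl}-6-(3,4-dimethoxyphenyl)cyclohex-4-en-1-yl]ethan-1-one
Conditions: MeMgBr, THF, 0 °C; aq. NH4Cl
Reagents that add atoms: methylmagnesium bromide, C[Mg]Br
Why: Grignard addition to the N‑methoxy‑N‑methylamide stops at the chelated tetrahedral adduct, so the methyl ketone is released only on work‑up.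

**Step 14**
Reactants: 21 ferulic acid
Product: 23 (E)-3-{4-[(tert-butyldimethylsilyl)oxy]-3-methoxyphenyl}prop-2-enoic acid, via bis-silyl ferulate 22 (not isolated)
Conditions: TBSCl (2.5 equiv), imidazole, DMF, rt; then AcOH/THF/H2O, rt
Reagents that add atoms: tert-butyldimethylsilyl chloride, CC(C)(C)[Si](C)(C)Cl
Why: Exhaustive silylation followed by selective hydrolysis of the much more labile silyl ester leaves the aryl silyl ether.

**Step 15**
Reactants: 23 (E)-3-{4-[(tert-butyldimethylsilyl)oxy]-3-methoxyphenyl}prop-2-enoic acid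
Product: 24 (E)-3-{4-[(tert-butyldimethylsilyl)oxy]-3-methoxyphenyl}prop-2-enoyl chloride
Conditions: (COCl)2, DMF (cat.), CH2Cl2, 0 °C → rt; concentrated and used crude
Reagents that add atoms: oxalyl chloride, ClC(=O)C(Cl)=O
Why: Acid chloride formation through the catalytic chloroiminium species under conditions that aryl silyl ethers tolerate.

**Step 16**
Reactants: 20 1-[(1R,2S,6R)-2-{4-[(tert-butyldimethylsilyl)oxy]-3-methoxyphenyl}-6-(3,4-dimethoxyphenyl)cyclohex-4-en-1-yl]ethan-1-one; 24 (E)-3-{4-[(tert-butyldimethylsilyl)oxy]-3-methoxyphenyl}prop-2-enoyl chloride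
Product: 25 (2Z,4E)-5-{4-[(tert-butyldimethylsilyl)oxy]-3-methoxyphenyl}-1-[(1R,2S,6R)-2-{4-[(tert-butyldimethylsilyl)oxy]-3-methoxyphenyl}-6-(3,4-dimethoxyphenyl)cyclohex-4-en-1-yl]-3-hydroxypenta-2,4-dien-1-one (enol form of the 1,3-diketone)
Conditions: LiHMDS (2.2 equiv), THF, −78 °C; 24, −78 → −30 °C; aq. NH4Cl
Reagents that add atoms: none
Why: Claisen‑type C‑acylation of the kinetic lithium enolate, formed at the unhindered methyl group and not at the flanked tertiary C1–H, with the second equivalent of base storing the product as its diketonate.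

**Step 17**
Reactants: 25 (2Z,4E)-5-{4-[(tert-butyldimethylsilyl)oxy]-3-methoxyphenyl}-1-[(1R,2S,6R)-2-{4-[(tert-butyldimethylsilyl)oxy]-3-methoxyphenyl}-6-(3,4-dimethoxyphenyl)cyclohex-4-en-1-yl]-3-hydroxypenta-2,4-dien-1-one
Product: 26 (2Z,4E)-1-[(1R,2S,6R)-6-(3,4-dimethoxyphenyl)-2-(4-hydroxy-3-methoxyphenyl)cyclohex-4-en-1-yl]-3-hydroxy-5-(4-hydroxy-3-methoxyphenyl)penta-2,4-dien-1-one (target)
Conditions: Bu4NF, AcOH, THF, 0 °C
Reagents that add atoms: none
Why: Fluoride cleavage of both aryl silyl ethers, buffered with acetic acid so that the base‑sensitive enolised β‑diketone and the C1 stereocentre are not exposed to free phenoxide or fluoride basicity.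

**Compound list**

1 | coniferaldehyde | COc1cc(/C=C/C=O)ccc1O | starting material
2 | (E)-3-[3-methoxy-4-(tosyloxy)phenyl]prop-2-enal | COc1cc(/C=C/C=O)ccc1OS(=O)(=O)c1ccc(C)cc1 | intermediate
3 | dimethyl malonate | COC(=O)CC(=O)OC | starting material
4 | dimethyl 2-[(1S)-1-[3-methoxy-4-(tosyloxy)phenyl]-3-oxopropyl]malonate | COC(=O)C(C(=O)OC)[C@@H](c1ccc(OS(=O)(=O)c2ccc(C)cc2)c(OC)c1)CC=O | intermediate
5 | dimethyl 2-[(1S)-1-[3-methoxy-4-(tosyloxy)phenyl]but-3-yn-1-yl]malonate | COC(=O)C(C(=O)OC)[C@@H](c1ccc(OS(=O)(=O)c2ccc(C)cc2)c(OC)c1)CC#C | intermediate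
6 | 3,4-dimethoxybenzaldehyde | COc1ccc(C=O)cc1OC | starting material
7 | 4-(dimethoxymethyl)-1,2-dimethoxybenzene | COC(OC)c1ccc(OC)c(OC)c1 | intermediate
8 | 4-[chloro(methoxy)methyl]-1,2-dimethoxybenzene (racemic, not isolated) | COC(Cl)c1ccc(OC)c(OC)c1 | intermediate
9 | dimethyl 2-[(3,4-dimethoxyphenyl)(methoxy)methyl]-2-[(1R)-1-[3-methoxy-4-(tosyloxy)phenyl]but-3-yn-1-yl]malonate (both epimers at the methoxy-bearing carbon) | COC(=O)C(C(=O)OC)(C(OC)c1ccc(OC)c(OC)c1)[C@@H](c1ccc(OS(=O)(=O)c2ccc(C)cc2)c(OC)c1)CC#C | intermediate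
10 | dimethyl 2-[(3,4-dimethoxyphenyl)(methoxy)methyl]-2-[(1R)-1-[3-methoxy-4-(tosyloxy)phenyl]-4-(trimethylsilyl)but-3-yn-1-yl]malonate | COC(=O)C(C(=O)OC)(C(OC)c1ccc(OC)c(OC)c1)[C@@H](c1ccc(OS(=O)(=O)c2ccc(C)cc2)c(OC)c1)CC#C[Si](C)(C)C | intermediate
11 | dimethyl 2-[(3,4-dimethoxyphenyl)(methoxy)methyl]-2-[(1R,3Z)-4-(dicyclohexylboranyl)-1-[3-methoxy-4-(tosyloxy)phenyl]-4-(trimethylsilyl)but-3-en-1-yl]malonate (not isolated) | COC(=O)C(C(=O)OC)(C(OC)c1ccc(OC)c(OC)c1)[C@@H](c1ccc(OS(=O)(=O)c2ccc(C)cc2)c(OC)c1)C/C=C(\[Si](C)(C)C)B(C1CCCCC1)C1CCCCC1 | intermediate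
12 | dimethyl 2-[(3,4-dimethoxyphenyl)(methoxy)methyl]-2-[(1R,3Z)-1-[3-methoxy-4-(tosyloxy)phenyl]-4-(trimethylsilyl)but-3-en-1-yl]malonate (key-step precursor) | COC(=O)C(C(=O)OC)(C(OC)c1ccc(OC)c(OC)c1)[C@@H](c1ccc(OS(=O)(=O)c2ccc(C)cc2)c(OC)c1)C/C=C\[Si](C)(C)C | intermediate
13 | (3,4-dimethoxyphenyl)methylium ion carrying the quaternary malonate carbon of 12 (benzylic cation, not isolated) | COC(=O)C(C(=O)OC)([CH+]c1ccc(OC)c(OC)c1)[C@@H](c1ccc(OS(=O)(=O)c2ccc(C)cc2)c(OC)c1)C/C=C\[Si](C)(C)C | intermediate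
14 | 6-(3,4-dimethoxyphenyl)-1,1-bis(methoxycarbonyl)-2-[3-methoxy-4-(tosyloxy)phenyl]-5-(trimethylsilyl)cyclohexan-4-ylium, silicon on the face of the two aryl groups (β-silyl cation, not isolated) | COC(=O)C1(C(=O)OC)[C@@H](c2ccc(OS(=O)(=O)c3ccc(C)cc3)c(OC)c2)C[CH+][C@@H]([Si](C)(C)C)[C@H]1c1ccc(OC)c(OC)c1 | intermediate
15 | dimethyl (2R,6S)-6-(3,4-dimethoxyphenyl)-2-[3-methoxy-4-(tosyloxy)phenyl]cyclohex-4-ene-1,1-dicarboxylate (2,6-cis; key-step product) | COC(=O)C1(C(=O)OC)[C@@H](c2ccc(OS(=O)(=O)c3ccc(C)cc3)c(OC)c2)CC=C[C@H]1c1ccc(OC)c(OC)c1 | intermediate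
16 | methyl (2S,6R)-6-(3,4-dimethoxyphenyl)-2-[3-methoxy-4-(tosyloxy)phenyl]cyclohex-4-ene-1-carboxylate (both epimers at C1) | COC(=O)C1[C@@H](c2ccc(OS(=O)(=O)c3ccc(C)cc3)c(OC)c2)CC=C[C@H]1c1ccc(OC)c(OC)c1 | intermediate
17 | methyl (1R,2S,6R)-6-(3,4-dimethoxyphenyl)-2-(4-hydroxy-3-methoxyphenyl)cyclohex-4-ene-1-carboxylate (all-trans) | COC(=O)[C@@H]1[C@@H](c2ccc(O)c(OC)c2)CC=C[C@H]1c1ccc(OC)c(OC)c1 | intermediate
18 | methyl (1R,2S,6R)-2-{4-[(tert-butyldimethylsilyl)oxy]-3-methoxyphenyl}-6-(3,4-dimethoxyphenyl)cyclohex-4-ene-1-carboxylate | COC(=O)[C@@H]1[C@@H](c2ccc(O[Si](C)(C)C(C)(C)C)c(OC)c2)CC=C[C@H]1c1ccc(OC)c(OC)c1 | intermediate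
19 | (1R,2S,6R)-2-{4-[(tert-butyldimethylsilyl)oxy]-3-methoxyphenyl}-6-(3,4-dimethoxyphenyl)-N-methoxy-N-methylcyclohex-4-ene-1-carboxamide | CON(C)C(=O)[C@@H]1[C@@H](c2ccc(O[Si](C)(C)C(C)(C)C)c(OC)c2)CC=C[C@H]1c1ccc(OC)c(OC)c1 | intermediate
20 | 1-[(1R,2S,6R)-2-{4-[(tert-butyldimethylsilyl)oxy]-3-methoxyphenyl}-6-(3,4-dimethoxyphenyl)cyclohex-4-en-1-yl]ethan-1-one | CC(=O)[C@@H]1[C@@H](c2ccc(O[Si](C)(C)C(C)(C)C)c(OC)c2)CC=C[C@H]1c1ccc(OC)c(OC)c1 | intermediate
21 | ferulic acid | COc1cc(/C=C/C(O)=O)ccc1O | starting material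
22 | tert-butyldimethylsilyl (E)-3-{4-[(tert-butyldimethylsilyl)oxy]-3-methoxyphenyl}prop-2-enoate (not isolated) | COc1cc(/C=C/C(=O)O[Si](C)(C)C(C)(C)C)ccc1O[Si](C)(C)C(C)(C)C | intermediate
23 | (E)-3-{4-[(tert-butyldimethylsilyl)oxy]-3-methoxyphenyl}prop-2-enoic acid | COc1cc(/C=C/C(O)=O)ccc1O[Si](C)(C)C(C)(C)C | intermediate
24 | (E)-3-{4-[(tert-butyldimethylsilyl)oxy]-3-methoxyphenyl}prop-2-enoyl chloride | COc1cc(/C=C/C(Cl)=O)ccc1O[Si](C)(C)C(C)(C)C | intermediate
25 | (2Z,4E)-5-{4-[(tert-butyldimethylsilyl)oxy]-3-methoxyphenyl}-1-[(1R,2S,6R)-2-{4-[(tert-butyldimethylsilyl)oxy]-3-methoxyphenyl}-6-(3,4-dimethoxyphenyl)cyclohex-4-en-1-yl]-3-hydroxypenta-2,4-dien-1-one | COc1cc(/C=C/C(O)=C/C(=O)[C@@H]2[C@@H](c3ccc(O[Si](C)(C)C(C)(C)C)c(OC)c3)CC=C[C@H]2c2ccc(OC)c(OC)c2)ccc1O[Si](C)(C)C(C)(C)C | intermediate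
26 | (2Z,4E)-1-[(1R,2S,6R)-6-(3,4-dimethoxyphenyl)-2-(4-hydroxy-3-methoxyphenyl)cyclohex-4-en-1-yl]-3-hydroxy-5-(4-hydroxy-3-methoxyphenyl)penta-2,4-dien-1-one | COc1cc(/C=C/C(O)=C/C(=O)[C@@H]2[C@@H](c3ccc(O)c(OC)c3)CC=C[C@H]2c2ccc(OC)c(OC)c2)ccc1O | target

**Totals**

Total step count: 17.
Longest linear sequence: 14 steps (1, 2, 3, 5, 6, 7, 8, 9, 10, 11, 12, 13, 16, 17, from coniferaldehyde).

**Steps most likely to fail**

1. Step 8. The benzylic cation may be captured by the neighbouring C2 aryl ring (five‑membered Friedel–Crafts closure) or the vinylsilane may be protodesilylated before it cyclises; the two faces of the cation may also be discriminated poorly, eroding the 2,6‑cis selectivity. The fallback sets out from alkyne 5 and returns at 15, closing the ring by metathesis instead of by cation capture. Semihydrogenation of 5 (H2, Pd/CaCO3 poisoned with Pb(OAc)2, quinoline) would give dimethyl 2-[(1S)-1-[3-methoxy-4-(tosyloxy)phenyl]but-3-en-1-yl]malonate F1. Its sodium enolate would be alkylated at the benzylic terminus of methyl (E)-3-(3,4-dimethoxyphenyl)prop-2-en-1-yl carbonate F2 (from commercial 3,4‑dimethoxycinnamyl alcohol and methyl chloroformate) with [Ir(cod)Cl]2 and a chiral binaphthol‑derived phosphoramidite ligand, the ligand enantiomer being chosen to set the (S) allylic carbon. This would give the diene dimethyl 2-[(1S)-1-(3,4-dimethoxyphenyl)prop-2-en-1-yl]-2-[(1R)-1-[3-methoxy-4-(tosyloxy)phenyl]but-3-en-1-yl]malonate F3. Ring‑closing metathesis with the second‑generation Grubbs catalyst (CH2Cl2, 40 °C) would then form C4=C5 and deliver 15.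

2. Step 5. Bond formation at the congested tertiary malonate carbon may be outrun by ionisation and self‑condensation of the α‑chloro ether. The fallback sets out from 5 and returns at 9, reaching the same benzylic ether through the carbonyl oxidation level. C‑acylation of the sodium enolate of 5 with 3,4‑dimethoxybenzoyl chloride (THF, 0 °C) would give dimethyl 2-(3,4-dimethoxybenzoyl)-2-[(1R)-1-[3-methoxy-4-(tosyloxy)phenyl]but-3-yn-1-yl]malonate F4. Reduction of the aryl ketone (NaBH4, CeCl3·7H2O, MeOH, −40 °C) would give dimethyl 2-[(3,4-dimethoxyphenyl)(hydroxy)methyl]-2-[(1R)-1-[3-methoxy-4-(tosyloxy)phenyl]but-3-yn-1-yl]malonate F5. O‑Methylation without alkoxide formation (Me3OBF4, 1,8‑bis(dimethylamino)naphthalene, CH2Cl2), so that no retro‑aldol cleavage can occur, would give 9.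

3. Step 16. O‑acylation or double acylation of the enolate, or proton transfer from the product to unreacted enolate, may divert the acylation. The fallback sets out from 20 (and from 1) and returns at 25, replacing the acylation by an aldol addition and an oxidation. Silylation of 1 (TBSCl, imidazole, DMF) would give (E)-3-{4-[(tert-butyldimethylsilyl)oxy]-3-methoxyphenyl}prop-2-enal F6. The lithium enolate of 20 (LiHMDS, THF, −78 °C) should add 1,2 to F6 to give (E)-5-{4-[(tert-butyldimethylsilyl)oxy]-3-methoxyphenyl}-1-[(1R,2S,6R)-2-{4-[(tert-butyldimethylsilyl)oxy]-3-methoxyphenyl}-6-(3,4-dimethoxyphenyl)cyclohex-4-en-1-yl]-3-hydroxypent-4-en-1-one F7 (both epimers at the carbinol carbon). Oxidation of the allylic β‑hydroxy ketone with Dess–Martin periodinane (CH2Cl2, NaHCO3, 0 °C) would give 25.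

**Further compounds**

F1 | step 8 | dimethyl 2-[(1S)-1-[3-methoxy-4-(tosyloxy)phenyl]but-3-en-1-yl]malonate | COC(=O)C(C(=O)OC)[C@@H](c1ccc(OS(=O)(=O)c2ccc(C)cc2)c(OC)c1)CC=C
F2 | step 8 | methyl (E)-3-(3,4-dimethoxyphenyl)prop-2-en-1-yl carbonate | COC(=O)OC/C=C/c1ccc(OC)c(OC)c1
F3 | step 8 | dimethyl 2-[(1S)-1-(3,4-dimethoxyphenyl)prop-2-en-1-yl]-2-[(1R)-1-[3-methoxy-4-(tosyloxy)phenyl]but-3-en-1-yl]malonate | COC(=O)C(C(=O)OC)([C@@H](c1ccc(OS(=O)(=O)c2ccc(C)cc2)c(OC)c1)CC=C)[C@@H](C=C)c1ccc(OC)c(OC)c1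
F4 | step 5 | dimethyl 2-(3,4-dimethoxybenzoyl)-2-[(1R)-1-[3-methoxy-4-(tosyloxy)phenyl]but-3-yn-1-yl]malonate | COC(=O)C(C(=O)OC)(C(=O)c1ccc(OC)c(OC)c1)[C@@H](c1ccc(OS(=O)(=O)c2ccc(C)cc2)c(OC)c1)CC#C
F5 | step 5 | dimethyl 2-[(3,4-dimethoxyphenyl)(hydroxy)methyl]-2-[(1R)-1-[3-methoxy-4-(tosyloxy)phenyl]but-3-yn-1-yl]malonate (both epimers at the carbinol carbon) | COC(=O)C(C(=O)OC)(C(O)c1ccc(OC)c(OC)c1)[C@@H](c1ccc(OS(=O)(=O)c2ccc(C)cc2)c(OC)c1)CC#C
F6 | step 16 | (E)-3-{4-[(tert-butyldimethylsilyl)oxy]-3-methoxyphenyl}prop-2-enal | COc1cc(/C=C/C=O)ccc1O[Si](C)(C)C(C)(C)C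
F7 | step 16 | (E)-5-{4-[(tert-butyldimethylsilyl)oxy]-3-methoxyphenyl}-1-[(1R,2S,6R)-2-{4-[(tert-butyldimethylsilyl)oxy]-3-methoxyphenyl}-6-(3,4-dimethoxyphenyl)cyclohex-4-en-1-yl]-3-hydroxypent-4-en-1-one (both epimers at the carbinol carbon) | COc1cc(/C=C/C(O)CC(=O)[C@@H]2[C@@H](c3ccc(O[Si](C)(C)C(C)(C)C)c(OC)c3)CC=C[C@H]2c2ccc(OC)c(OC)c2)ccc1O[Si](C)(C)C(C)(C)C
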